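**Strategy.** Ring C is disconnected at C4a–C4, C4–C3 and O1–C2: the C4 carbonyl, flanked by C4a of the tetraoxygenated ring A and by the C3=C2–aryl unit, is taken from carbon monoxide. A palladium-catalysed carbonylative coupling of an ortho-iodophenol with 3,4,5-trimethoxyphenylacetylene, run in diethylamine, should assemble the ynone and close the pyranone in one operation. The precursor is a 2-iodophenol whose iodine lies between the free hydroxyl (future O1, next to the two methoxy groups) and a benzyl-capped oxygen (future 5-OH). This placement fixes the 5,7,8 pattern and leaves only one oxygen able to cyclise. Hydroxylation at C3 and hydrogenolysis finish the target.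

Key step: step 6

Remark on the chemistry: the target has no stereocentre; the only chiral species on the route, a transient epoxide, is racemic and is consumed in the flask in which it forms.

**Step 1**
Reactants: 1 3-hydroxy-4,5-dimethoxybenzaldehyde
Product: 2 3,4-dimethoxy-5-(methoxymethoxy)benzaldehyde
Conditions: MOMCl, K2CO3, acetone, 0 °C to rt
Reagents that add atoms: chloromethyl methyl ether, COCCl
Why: Williamson-type O-alkylation of the phenoxide by the reactive α-chloro ether should give the MOM acetal cleanly, the aldehyde being inert to carbonate.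

**Step 2**
Reactants: 2 3,4-dimethoxy-5-(methoxymethoxy)benzaldehyde
Product: 4 3,4-dimethoxy-5-(methoxymethoxy)phenol, via aryl formate 3 (not isolated)
Conditions: mCPBA, CH2Cl2, 0 °C to rt; aqueous NaHCO3 wash; then K2CO3 (cat.), MeOH, rt
Reagents that add atoms: 3-chloroperoxybenzoic acid, OOC(=O)c1cccc(Cl)c1
Why: Baeyer–Villiger (Dakin-type) oxidation, in which the electron-rich aryl group, activated by the para methoxy group, migrates in the Criegee intermediate in preference to hydride, followed by base-catalysed methanolysis of the aryl formate that leaves the MOM acetal untouched.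

**Step 3**
Reactants: 4 3,4-dimethoxy-5-(methoxymethoxy)phenol
Product: 5 5-(benzyloxy)-1,2-dimethoxy-3-(methoxymethoxy)benzene
Conditions: BnBr, K2CO3, DMF, rt
Reagents that add atoms: benzyl bromide, BrCc1ccccc1
Why: Williamson ether synthesis on an unhindered phenoxide with a benzylic bromide; benzyl is chosen because it should survive acid, amine, carbonylation and dioxirane and leave by hydrogenolysis at the end.

**Step 4**
Reactants: 5 5-(benzyloxy)-1,2-dimethoxy-3-(methoxymethoxy)benzene
Product: 7 1-(benzyloxy)-2-iodo-4,5-dimethoxy-3-(methoxymethoxy)benzene, via aryllithium 6 (not isolated)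
Conditions: n-BuLi, THF, −78 to 0 °C; then I2, THF, −78 °C to rt
Reagents that add atoms: iodine, II
Why: Directed ortho-metalation, in which the ring hydrogen flanked by the chelating MOM acetal and the benzyloxy group is the kinetically preferred site (MOM outranks methoxy as a director, so the C–H between benzyloxy and methoxy is less activated), followed by iodinolysis of the aryllithium, which places iodine on the carbon that becomes C4a.

**Step 5**
Reactants: 7 1-(benzyloxy)-2-iodo-4,5-dimethoxy-3-(methoxymethoxy)benzene
Product: 8 3-(benzyloxy)-2-iodo-5,6-dimethoxyphenol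
Conditions: HCl (3 M aq.), MeOH, 40 °C
Reagents that add atoms: none
Why: Acid-catalysed acetal cleavage (transacetalisation to dimethoxymethane) should free only the MOM-protected phenol, since the benzyl ether, the methyl ethers and the aryl iodide are inert to dilute methanolic HCl.

**Step 6**
Reactants: 8 3-(benzyloxy)-2-iodo-5,6-dimethoxyphenol; 9 5-ethynyl-1,2,3-trimethoxybenzene; 10 carbon monoxide
Product: 13 5-(benzyloxy)-7,8-dimethoxy-2-(3,4,5-trimethoxyphenyl)-4H-chromen-4-one, via hydroxyaryl ynone 11 (not isolated), via diethylamino enaminone 12 (not isolated)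
Conditions: PdCl2(PPh3)2 (5 mol %), Et2NH, CO (20 bar), 120 °C, autoclave, no copper salt
Reagents that add atoms: none
Why: Zerovalent palladium, formed in situ from PdCl2(PPh3)2, inserts into the C–I bond of 8; CO then inserts to give an aroylpalladium species, which is intercepted by the acetylide generated from 9 and Et2NH, and reductive elimination releases ynone 11 with the new C4a–C4 and C4–C3 bonds. The closest known reaction type is the carbonylative Sonogashira coupling of 2-iodophenols with terminal alkynes that leads directly to flavones. Diethylamine adds in conjugate fashion to 11 to give enaminone 12, and the phenol then attacks C2 and expels the amine (addition–elimination), so ring C closes in a net 6-endo mode through the O1–C2 bond. No stereocentre is created. The step needs carbonylation to outrun direct alkynylation and needs pyranone closure over five-membered aurone closure: CO pressure and the absence of copper should secure the first, and the enaminone, electrophilic only at C2, should secure the second. Which oxygen cyclises and where the ring fuses is fixed by the substrate, because iodine sits on the future C4a and the only other flanking oxygen is benzylated.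

**Step 7**
Reactants: 13 5-(benzyloxy)-7,8-dimethoxy-2-(3,4,5-trimethoxyphenyl)-4H-chromen-4-one
Product: 15 5-(benzyloxy)-3-hydroxy-7,8-dimethoxy-2-(3,4,5-trimethoxyphenyl)-4H-chromen-4-one, via flavone epoxide 14 (not isolated)
Conditions: dimethyldioxirane (acetone solution, excess, in portions), CH2Cl2, 0 °C to rt; then TsOH·H2O (cat.), CH2Cl2, rt
Reagents that add atoms: dimethyldioxirane, CC1(C)OO1
Why: Dioxirane epoxidation of the enol-ether-like C2=C3 bond followed by acid-catalysed epoxide-to-enol isomerisation (C2–O cleavage to the cation stabilised by O1 and the aryl group, then loss of H3) should deliver the 3-hydroxyflavone; the racemic epoxide loses both stereocentres on opening.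

**Step 8**
Reactants: 15 5-(benzyloxy)-3-hydroxy-7,8-dimethoxy-2-(3,4,5-trimethoxyphenyl)-4H-chromen-4-one
Product: 16 3,5-dihydroxy-7,8-dimethoxy-2-(3,4,5-trimethoxyphenyl)-4H-chromen-4-one
Conditions: H2 (1 atm), Pd/C (10 wt %), EtOAc–MeOH, rt
Reagents that add atoms: none
Why: Heterogeneous catalytic hydrogenolysis should cleave the benzylic C–O bond, while the tetrasubstituted vinylogous-ester C2=C3 bond, the ketone and the methyl ethers are expected to stay untouched at 1 atm and room temperature.

**Compound list**

1 | 3-hydroxy-4,5-dimethoxybenzaldehyde | COc1cc(C=O)cc(O)c1OC | starting material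
2 | 3,4-dimethoxy-5-(methoxymethoxy)benzaldehyde | COCOc1cc(C=O)cc(OC)c1OC | intermediate
3 | 3,4-dimethoxy-5-(methoxymethoxy)phenyl formate | COCOc1cc(OC=O)cc(OC)c1OC | intermediate (not isolated)
4 | 3,4-dimethoxy-5-(methoxymethoxy)phenol | COCOc1cc(O)cc(OC)c1OC | intermediate
5 | 5-(benzyloxy)-1,2-dimethoxy-3-(methoxymethoxy)benzene | COCOc1cc(OCc2ccccc2)cc(OC)c1OC | intermediate
6 | [2-(benzyloxy)-4,5-dimethoxy-6-(methoxymethoxy)phenyl]lithium | [Li]c1c(OCc2ccccc2)cc(OC)c(OC)c1OCOC | intermediate (not isolated)
7 | 1-(benzyloxy)-2-iodo-4,5-dimethoxy-3-(methoxymethoxy)benzene | COCOc1c(I)c(OCc2ccccc2)cc(OC)c1OC | intermediate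
8 | 3-(benzyloxy)-2-iodo-5,6-dimethoxyphenol | COc1cc(OCc2ccccc2)c(I)c(O)c1OC | intermediate
9 | 5-ethynyl-1,2,3-trimethoxybenzene | C#Cc1cc(OC)c(OC)c(OC)c1 | starting material
10 | carbon monoxide | [C-]#[O+] | starting material
11 | 1-[6-(benzyloxy)-2-hydroxy-3,4-dimethoxyphenyl]-3-(3,4,5-trimethoxyphenyl)prop-2-yn-1-one | COc1cc(OCc2ccccc2)c(C(=O)C#Cc2cc(OC)c(OC)c(OC)c2)c(O)c1OC | intermediate (not isolated)
12 | (E)-1-[6-(benzyloxy)-2-hydroxy-3,4-dimethoxyphenyl]-3-(diethylamino)-3-(3,4,5-trimethoxyphenyl)prop-2-en-1-one (geometry of no consequence for the closure) | CCN(CC)/C(=C/C(=O)c1c(O)c(OC)c(OC)cc1OCc1ccccc1)c1cc(OC)c(OC)c(OC)c1 | intermediate (not isolated)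
13 | 5-(benzyloxy)-7,8-dimethoxy-2-(3,4,5-trimethoxyphenyl)-4H-chromen-4-one (5-benzyloxy-7,8,3',4',5'-pentamethoxyflavone) | COc1cc(-c2cc(=O)c3c(OCc4ccccc4)cc(OC)c(OC)c3o2)cc(OC)c1OC | intermediate
14 | 2,3-epoxide of 13: 5-(benzyloxy)-2,3-epoxy-7,8-dimethoxy-2-(3,4,5-trimethoxyphenyl)chroman-4-one, racemic, oxirane cis-fused to ring C (C2 aryl and C3–H on the same face), one enantiomer drawn | COc1cc(cc(OC)c1OC)[C@@]12O[C@@H]1C(=O)c1c(OCc3ccccc3)cc(OC)c(OC)c1O2 | intermediate (not isolated)
15 | 5-(benzyloxy)-3-hydroxy-7,8-dimethoxy-2-(3,4,5-trimethoxyphenyl)-4H-chromen-4-one | COc1cc(-c2oc3c(OC)c(OC)cc(OCc4ccccc4)c3c(=O)c2O)cc(OC)c1OC | intermediate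
16 | 3,5-dihydroxy-7,8-dimethoxy-2-(3,4,5-trimethoxyphenyl)-4H-chromen-4-one (3,5-dihydroxy-7,8,3',4',5'-pentamethoxyflavone) | COc1cc(-c2oc3c(OC)c(OC)cc(O)c3c(=O)c2O)cc(OC)c1OC | target

**Totals**

Total step count: 8. Longest linear sequence: 8 steps (1 to 16); alkyne 9 and carbon monoxide 10 enter at step 6.

**Steps most likely to fail**

Step 6. Oxidative addition into the doubly ortho-substituted, electron-rich C–I bond may be so slow that catalyst decay, reductive loss of iodine, direct (non-carbonylative) alkynylation leading to a benzofuran, or capture of the aroylpalladium species by diethylamine takes over. The fallback builds the same ynone by organometallic acylation, sets out from iodide 7 and alkyne 9, and returns to the route at flavone 13. Alkyne 9 is deprotonated (n-BuLi, THF, −78 °C) and quenched with N-methoxy-N-methylcarbamoyl chloride to give N-methoxy-N-methyl-3-(3,4,5-trimethoxyphenyl)prop-2-ynamide F1. Iodine–lithium exchange of 7 (n-BuLi, THF, −78 °C) regenerates aryllithium 6, which should add to F1 and, after quench with aqueous HCl, give 1-[6-(benzyloxy)-3,4-dimethoxy-2-(methoxymethoxy)phenyl]-3-(3,4,5-trimethoxyphenyl)prop-2-yn-1-one F2. Methanolic HCl then removes the MOM group to give hydroxy ynone 11, and warming with Et2NH in EtOH should close ring C through enaminone 12 to 13.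

Step 4. Deprotonation of the benzylic CH2 (followed by [1,2]-Wittig rearrangement), or metalation at the ring C–H between the benzyloxy and methoxy groups, may compete with the wanted lithiation. The fallback introduces iodine by electrophilic substitution before any benzyl ether exists, sets out from aldehyde 1, and returns at iodide 7. Iodination of 1 ortho to the free hydroxyl (ICl, pyridine, dioxane, rt; the site is also para to the 5-methoxy group, as in the 2-iodination of isovanillin) should give 3-hydroxy-2-iodo-4,5-dimethoxybenzaldehyde F3. MOMCl and K2CO3 in acetone convert it into 2-iodo-4,5-dimethoxy-3-(methoxymethoxy)benzaldehyde F4. Baeyer–Villiger oxidation with mCPBA gives 2-iodo-4,5-dimethoxy-3-(methoxymethoxy)phenyl formate F5, which is not isolated but methanolysed (K2CO3, MeOH) to 2-iodo-4,5-dimethoxy-3-(methoxymethoxy)phenol F6. Benzylation (BnBr, K2CO3, DMF) then gives 7.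

Step 7. Epoxidation of the conjugated C2=C3 bond may stall, or the dioxirane may attack the electron-rich rings or the benzylic CH2 instead. The fallback is metalation–borylation–oxidation at C3, sets out from flavone 13, and returns at flavonol 15. Deprotonation with LiN(iPr)2 in THF at −78 °C should give [5-(benzyloxy)-7,8-dimethoxy-4-oxo-2-(3,4,5-trimethoxyphenyl)-4H-chromen-3-yl]lithium F7. B(OMe)3 traps it as lithium [5-(benzyloxy)-7,8-dimethoxy-4-oxo-2-(3,4,5-trimethoxyphenyl)-4H-chromen-3-yl]trimethoxyborate F8, and AcOH with 30% H2O2 (0 °C to rt, same flask) oxidises the C–B bond to give 15.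

**Further compounds**

F1 | step 6 | N-methoxy-N-methyl-3-(3,4,5-trimethoxyphenyl)prop-2-ynamide | CON(C)C(=O)C#Cc1cc(OC)c(OC)c(OC)c1
F2 | step 6 | 1-[6-(benzyloxy)-3,4-dimethoxy-2-(methoxymethoxy)phenyl]-3-(3,4,5-trimethoxyphenyl)prop-2-yn-1-one | COCOc1c(C(=O)C#Cc2cc(OC)c(OC)c(OC)c2)c(OCc2ccccc2)cc(OC)c1OC
F3 | step 4 | 3-hydroxy-2-iodo-4,5-dimethoxybenzaldehyde | COc1cc(C=O)c(I)c(O)c1OC
F4 | step 4 | 2-iodo-4,5-dimethoxy-3-(methoxymethoxy)benzaldehyde | COCOc1c(I)c(C=O)cc(OC)c1OC
F5 | step 4 | 2-iodo-4,5-dimethoxy-3-(methoxymethoxy)phenyl formate | COCOc1c(I)c(OC=O)cc(OC)c1OC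
F6 | step 4 | 2-iodo-4,5-dimethoxy-3-(methoxymethoxy)phenol | COCOc1c(I)c(O)cc(OC)c1OC
F7 | step 7 | [5-(benzyloxy)-7,8-dimethoxy-4-oxo-2-(3,4,5-trimethoxyphenyl)-4H-chromen-3-yl]lithium | COc1cc(-c2oc3c(OC)c(OC)cc(OCc4ccccc4)c3c(=O)c2[Li])cc(OC)c1OC
F8 | step 7 | lithium [5-(benzyloxy)-7,8-dimethoxy-4-oxo-2-(3,4,5-trimethoxyphenyl)-4H-chromen-3-yl]trimethoxyborate | [Li+].CO[B-](OC)(OC)c1c(-c2cc(OC)c(OC)c(OC)c2)oc2c(OC)c(OC)cc(OCc3ccccc3)c2c1=O
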